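**Plan**

Indane numbering of the target is used: C-1 carries the hydroxy(aryl)methyl arm, C-2 the 3,5-dihydroxyphenyl group, C-3 the 4-hydroxyphenyl group; ring A is the fused benzene ring (oxygens at C-4 and C-6).
Retrosynthesis: remove six O-benzyl groups; carbinol back to ketone; cut the C3–aryl bond to leave a phenylsulfonyl group at C-3; then cut C1–C7a and C2–C3 together, which gives an ortho-bromobenzyl phenyl sulfone and a chalcone.
Enabling feature: C-3 is benzylic to ring A and ortho/para to its two oxygens, so it can hold a sulfonyl group first as carbanion stabiliser and later as leaving group; C-1 and C-2 are the alpha and beta carbons of the side-chain ketone (a chalcone); C-7a lies ortho to C-3, within reach of the enolate.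
Forward: chalcone 3 and sulfone 8 are made separately; one flask joins them by Michael addition and palladium enolate arylation and so builds the five-membered ring; aryl-for-sulfonyl exchange, ketone reduction and hydrogenolysis finish the route.
Stereochemistry: C-2 from the chiral phase-transfer catalyst in the Michael step; C-1 by equilibration (alpha to the ketone, trans to the C-2 aryl); C-3 by aryl delivery to the benzylic cation anti to the C-2 aryl; the carbinol by CBS reagent control, which also turns any minor enantiomer into a separable diastereomer.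

Key step: step 5

Remark: compounds 1, 2, 4, 7 and 11 (the last as a THF solution) are taken as catalogue chemicals.

**Route**

Step 1
Reactants: 1 4'-(benzyloxy)acetophenone; 2 3,5-bis(benzyloxy)benzaldehyde
Product: 3 (E)-3-[3,5-bis(benzyloxy)phenyl]-1-[4-(benzyloxy)phenyl]prop-2-en-1-one
Conditions: aq NaOH (0.3 equiv), EtOH, rt
Reagents that add atoms: none
Why: Claisen–Schmidt (crossed aldol) condensation, in which the methyl ketone enolate adds to the non-enolisable aldehyde and dehydration gives the conjugated (E)-enone as the thermodynamic alkene.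

Step 2
Reactants: 4 1,3-bis(benzyloxy)-5-bromobenzene
Product: 5 2,4-bis(benzyloxy)-6-bromobenzaldehyde
Conditions: POCl3 (1.5 equiv), DMF, 0 → 80 °C; then H2O
Reagents that add atoms: N,N-dimethylformamide, CN(C)C=O; water, O
Why: Vilsmeier–Haack formylation, in which the chloroiminium ion should attack the position para to one benzyloxy group and ortho to the other (two equivalent sites next to bromine) in preference to the more hindered site between the two benzyloxy groups, and the iminium salt is hydrolysed on work-up.

Step 3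
Reactants: 5 2,4-bis(benzyloxy)-6-bromobenzaldehyde
Product: 6 [2,4-bis(benzyloxy)-6-bromophenyl]methanol
Conditions: NaBH4, THF–MeOH, 0 °C
Reagents that add atoms: none
Why: Hydride reduction of the aryl aldehyde with NaBH4, to which the aryl bromide and the benzyl ethers are inert.

Step 4
Reactants: 6 [2,4-bis(benzyloxy)-6-bromophenyl]methanol; 7 sodium benzenesulfinate
Product: 8 1,5-bis(benzyloxy)-3-bromo-2-[(phenylsulfonyl)methyl]benzene
Conditions: 7 (1.5 equiv), CF3CO2H (2 equiv), CH2Cl2, 0 °C → rt
Reagents that add atoms: none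
Why: Acid-promoted SN1-type substitution, in which the benzylic cation stabilised by the ortho- and para-benzyloxy groups is captured at sulfur by benzenesulfinic acid to give the sulfone as the thermodynamic S-alkylation product.

Step 5
Reactants: 8 1,5-bis(benzyloxy)-3-bromo-2-[(phenylsulfonyl)methyl]benzene; 3 (E)-3-[3,5-bis(benzyloxy)phenyl]-1-[4-(benzyloxy)phenyl]prop-2-en-1-one
Product: 10 [(1R,2S,3S)-4,6-bis(benzyloxy)-2-[3,5-bis(benzyloxy)phenyl]-3-(phenylsulfonyl)-2,3-dihydro-1H-inden-1-yl][4-(benzyloxy)phenyl]methanone (all-trans), via Michael adduct 9 (not isolated)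
Conditions: N-(9-anthracenylmethyl)-O-allylcinchonidinium bromide (10 mol %), 50% aq KOH (0.5 equiv), toluene, −20 °C; then Pd(OAc)2 (5 mol %), XPhos (10 mol %), K3PO4 (3 equiv), 80 °C
Reagents that add atoms: none
Why: Proposed new method: under phase transfer the sulfonyl-stabilised benzylic carbanion of 8, ion-paired with the chiral ammonium cation, adds 1,4 to the non-enolisable chalcone 3 to give 9; zerovalent palladium then inserts into the aryl C–Br bond and the ketone enolate is C-arylated through a six-membered aryl–palladium–enolate metallacycle, so the negative charge is relayed from C-3 to C-1 and the bonds C2–C3 and C1–C7a form in one flask. The closest known reaction types are the phase-transfer-catalysed Michael addition of carbon acids to chalcones and the palladium-catalysed intramolecular α-arylation of ketones; their union, with a benzylic sulfone acting as a three-carbon donor–acceptor partner of an enone, is the new element. The five-membered ring closes by C(sp2)–C(sp3) reductive elimination at divalent palladium, a five-ring closure in which the enolate C=C lies outside the ring (5-exo with respect to the enolate). C-2 is fixed in the Michael step by the catalyst, whose cation shields one face of the enone while it carries the carbanion; C-1 (alpha to the ketone) and C-3 (alpha to the sulfone) remain acidic and should settle under the basic conditions in the all-trans arrangement, and C-3 is renewed in step 6 in any case. The step needs conjugate addition before oxidative addition (secured by adding the palladium catalyst only after the addition is complete), C-arylation of the enolate in preference to arylation of the sulfonyl carbanion (only the enolate carbon can reach the bromide-bearing carbon in a five-membered closure; the sulfonyl carbanion would have to close a three-membered ring) and no retro-Michael erosion at C-2 (reversal of a C–C sigma bond to an enone and a carbanion of like basicity is uphill).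

Step 6
Reactants: 10 [(1R,2S,3S)-4,6-bis(benzyloxy)-2-[3,5-bis(benzyloxy)phenyl]-3-(phenylsulfonyl)-2,3-dihydro-1H-inden-1-yl][4-(benzyloxy)phenyl]methanone; 11 4-(benzyloxy)phenylmagnesium bromide
Product: 13 [(1R,2S,3R)-4,6-bis(benzyloxy)-2-[3,5-bis(benzyloxy)phenyl]-3-[4-(benzyloxy)phenyl]-2,3-dihydro-1H-inden-1-yl][4-(benzyloxy)phenyl]methanone, via arylzinc bromide 12 (not isolated)
Conditions: 11 (2.5 equiv), ZnBr2 (3 equiv), THF, 0 °C; then 10, CH2Cl2–THF, 0 °C → rt
Reagents that add atoms: none
Why: Substitution of a sulfone by an organozinc reagent through a Lewis-acid-generated stabilised cation (the reaction type known for α-alkoxy and indolylmethyl sulfones), in which ZnBr2 ionises the C3–sulfinate bond because the cation is conjugated with the C-4 and C-6 oxygens of ring A and the aryl group is delivered from zinc to the face anti to the neighbouring C-2 aryl group, so that C-3 should end trans to C-2 whatever the configuration of the sulfone carbon was.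

Step 7
Reactants: 13 [(1R,2S,3R)-4,6-bis(benzyloxy)-2-[3,5-bis(benzyloxy)phenyl]-3-[4-(benzyloxy)phenyl]-2,3-dihydro-1H-inden-1-yl][4-(benzyloxy)phenyl]methanone
Product: 14 (S)-[(1R,2S,3R)-4,6-bis(benzyloxy)-2-[3,5-bis(benzyloxy)phenyl]-3-[4-(benzyloxy)phenyl]-2,3-dihydro-1H-inden-1-yl][4-(benzyloxy)phenyl]methanol
Conditions: 2-methyl-CBS-oxazaborolidine (20 mol %, used as the enantiomer that delivers the (S)-carbinol), BH3·SMe2 (1 equiv), THF, −20 °C; MeOH quench
Reagents that add atoms: none
Why: Corey–Bakshi–Shibata reduction, in which the aryl ketone binds to the oxazaborolidine–borane complex with its aryl flank turned away from the catalyst and hydride is delivered to the face that gives the (S)-carbinol under reagent control, while any residual enantiomeric ketone becomes a diastereomer that chromatography removes.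

Step 8
Reactants: 14 (S)-[(1R,2S,3R)-4,6-bis(benzyloxy)-2-[3,5-bis(benzyloxy)phenyl]-3-[4-(benzyloxy)phenyl]-2,3-dihydro-1H-inden-1-yl][4-(benzyloxy)phenyl]methanol
Product: 15 (1R,2S,3R)-2-(3,5-dihydroxyphenyl)-1-[(S)-hydroxy(4-hydroxyphenyl)methyl]-3-(4-hydroxyphenyl)-2,3-dihydro-1H-indene-4,6-diol
Conditions: H2 (1 atm), palladium on carbon (10% Pd/C), EtOAc–EtOH, rt
Reagents that add atoms: none
Why: Hydrogenolysis of the six aryl benzyl ethers over palladium under neutral conditions, which should leave the secondary benzylic alcohol and the ring stereocentres untouched, as in the debenzylation of para-benzyloxyphenyl carbinols.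

**Compound list**

1 | 4'-(benzyloxy)acetophenone | CC(=O)c1ccc(OCc2ccccc2)cc1 | starting material
2 | 3,5-bis(benzyloxy)benzaldehyde | O=Cc1cc(OCc2ccccc2)cc(OCc2ccccc2)c1 | starting material
3 | (E)-3-[3,5-bis(benzyloxy)phenyl]-1-[4-(benzyloxy)phenyl]prop-2-en-1-one | O=C(/C=C/c1cc(OCc2ccccc2)cc(OCc2ccccc2)c1)c1ccc(OCc2ccccc2)cc1 | intermediate
4 | 1,3-bis(benzyloxy)-5-bromobenzene | Brc1cc(OCc2ccccc2)cc(OCc2ccccc2)c1 | starting material
5 | 2,4-bis(benzyloxy)-6-bromobenzaldehyde | O=Cc1c(Br)cc(OCc2ccccc2)cc1OCc1ccccc1 | intermediate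
6 | [2,4-bis(benzyloxy)-6-bromophenyl]methanol | OCc1c(Br)cc(OCc2ccccc2)cc1OCc1ccccc1 | intermediate
7 | sodium benzenesulfinate | [Na+].[O-]S(=O)c1ccccc1 | starting material
8 | 1,5-bis(benzyloxy)-3-bromo-2-[(phenylsulfonyl)methyl]benzene | O=S(=O)(Cc1c(Br)cc(OCc2ccccc2)cc1OCc1ccccc1)c1ccccc1 | intermediate
9 | (3S)-4-[2,4-bis(benzyloxy)-6-bromophenyl]-3-[3,5-bis(benzyloxy)phenyl]-1-[4-(benzyloxy)phenyl]-4-(phenylsulfonyl)butan-1-one (both C-4 epimers) | O=C(C[C@@H](c1cc(OCc2ccccc2)cc(OCc2ccccc2)c1)C(c1c(Br)cc(OCc2ccccc2)cc1OCc1ccccc1)S(=O)(=O)c1ccccc1)c1ccc(OCc2ccccc2)cc1 | intermediate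
10 | [(1R,2S,3S)-4,6-bis(benzyloxy)-2-[3,5-bis(benzyloxy)phenyl]-3-(phenylsulfonyl)-2,3-dihydro-1H-inden-1-yl][4-(benzyloxy)phenyl]methanone | O=S(=O)(c1ccccc1)[C@@H]1c2c(OCc3ccccc3)cc(OCc3ccccc3)cc2[C@H](C(=O)c2ccc(OCc3ccccc3)cc2)[C@H]1c1cc(OCc2ccccc2)cc(OCc2ccccc2)c1 | intermediate
11 | 4-(benzyloxy)phenylmagnesium bromide | Br[Mg]c1ccc(OCc2ccccc2)cc1 | starting material
12 | 4-(benzyloxy)phenylzinc bromide | Br[Zn]c1ccc(OCc2ccccc2)cc1 | intermediate
13 | [(1R,2S,3R)-4,6-bis(benzyloxy)-2-[3,5-bis(benzyloxy)phenyl]-3-[4-(benzyloxy)phenyl]-2,3-dihydro-1H-inden-1-yl][4-(benzyloxy)phenyl]methanone | c1ccccc1COc1ccc([C@@H]2c3c(OCc4ccccc4)cc(OCc4ccccc4)cc3[C@H](C(=O)c3ccc(OCc4ccccc4)cc3)[C@H]2c2cc(OCc3ccccc3)cc(OCc3ccccc3)c2)cc1 | intermediate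
14 | (S)-[(1R,2S,3R)-4,6-bis(benzyloxy)-2-[3,5-bis(benzyloxy)phenyl]-3-[4-(benzyloxy)phenyl]-2,3-dihydro-1H-inden-1-yl][4-(benzyloxy)phenyl]methanol | c1ccccc1COc1ccc([C@@H]2c3c(OCc4ccccc4)cc(OCc4ccccc4)cc3[C@H]([C@H](O)c3ccc(OCc4ccccc4)cc3)[C@H]2c2cc(OCc3ccccc3)cc(OCc3ccccc3)c2)cc1 | intermediate
15 | (1R,2S,3R)-2-(3,5-dihydroxyphenyl)-1-[(S)-hydroxy(4-hydroxyphenyl)methyl]-3-(4-hydroxyphenyl)-2,3-dihydro-1H-indene-4,6-diol | Oc1ccc([C@@H]2c3c(O)cc(O)cc3[C@H]([C@H](O)c3ccc(O)cc3)[C@H]2c2cc(O)cc(O)c2)cc1 | target

**Count and risks**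

Total step count: 8. Longest linear sequence: 7 steps (4 → 5 → 6 → 8 → 10 → 13 → 14 → 15).

Step 5. The ion-paired Michael addition may discriminate the enone faces poorly, and the aqueous base and ammonium salt may slow the palladium cycle or allow intermolecular arylation of the sulfonyl carbanion. The sense of induction has to be established by experiment; the cinchoninium pseudoenantiomer of the catalyst is the first adjustment. Fallback with known chemistry, setting out from 8 and 3 and returning at 10: KOtBu in THF adds the sulfone to the chalcone without a chiral catalyst and gives the racemic Michael adduct F1, which is isolated. A separate palladium-catalysed intramolecular ketone α-arylation (Pd(OAc)2, XPhos, K3PO4, toluene, 80 °C) then closes the ring to the racemic all-trans indane, that is 10 together with the enantiomer of 10 F2. Preparative chromatography on a chiral stationary phase separates them and 10 re-enters at step 6.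

Step 6. ZnBr2 may ionise the sulfone too slowly, the cation may lose the C-2 proton (indene formation and erosion of configuration), or the electron-rich dibenzyloxyaryl rings of a second molecule may capture the cation before the aryl group is transferred. Fallback setting out from 10 and returning at 13: the sulfone is ionised in hexafluoroisopropanol with Bi(OTf)3 (5 mol %) in a large excess of phenol, so that mass action favours para Friedel–Crafts attack of phenol anti to the C-2 aryl and gives the free phenol ketone F3. O-Benzylation (BnBr, K2CO3, DMF) then gives 13.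

Step 7. The adjacent C-1 stereocentre and the bulk of the indanyl flank may oppose the reagent (double stereodifferentiation), which would give poor facial selectivity at the carbonyl. Fallback setting out from 13 and returning at 14: transfer hydrogenation with RuCl(p-cymene)[(S,S)-TsDPEN] in HCO2H–Et3N, which recognises the aryl ketone through an aryl–ligand contact and not through steric size. Whatever (R)-carbinol epimer F4 still forms is separated and oxidised back to 13 with Dess–Martin periodinane for another pass.

Further compounds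
F1 | step 5 | racemic 4-[2,4-bis(benzyloxy)-6-bromophenyl]-3-[3,5-bis(benzyloxy)phenyl]-1-[4-(benzyloxy)phenyl]-4-(phenylsulfonyl)butan-1-one (Michael adduct, all stereoisomers) | O=C(CC(c1cc(OCc2ccccc2)cc(OCc2ccccc2)c1)C(c1c(Br)cc(OCc2ccccc2)cc1OCc1ccccc1)S(=O)(=O)c1ccccc1)c1ccc(OCc2ccccc2)cc1
F2 | step 5 | [(1S,2R,3R)-4,6-bis(benzyloxy)-2-[3,5-bis(benzyloxy)phenyl]-3-(phenylsulfonyl)-2,3-dihydro-1H-inden-1-yl][4-(benzyloxy)phenyl]methanone (enantiomer of 10) | O=S(=O)(c1ccccc1)[C@H]1c2c(OCc3ccccc3)cc(OCc3ccccc3)cc2[C@@H](C(=O)c2ccc(OCc3ccccc3)cc2)[C@@H]1c1cc(OCc2ccccc2)cc(OCc2ccccc2)c1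
F3 | step 6 | [(1R,2S,3R)-4,6-bis(benzyloxy)-2-[3,5-bis(benzyloxy)phenyl]-3-(4-hydroxyphenyl)-2,3-dihydro-1H-inden-1-yl][4-(benzyloxy)phenyl]methanone | Oc1ccc([C@@H]2c3c(OCc4ccccc4)cc(OCc4ccccc4)cc3[C@H](C(=O)c3ccc(OCc4ccccc4)cc3)[C@H]2c2cc(OCc3ccccc3)cc(OCc3ccccc3)c2)cc1
F4 | step 7 | (R)-[(1R,2S,3R)-4,6-bis(benzyloxy)-2-[3,5-bis(benzyloxy)phenyl]-3-[4-(benzyloxy)phenyl]-2,3-dihydro-1H-inden-1-yl][4-(benzyloxy)phenyl]methanol (carbinol epimer of 14) | c1ccccc1COc1ccc([C@@H]2c3c(OCc4ccccc4)cc(OCc4ccccc4)cc3[C@H]([C@@H](O)c3ccc(OCc4ccccc4)cc3)[C@H]2c2cc(OCc3ccccc3)cc(OCc3ccccc3)c2)cc1
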